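## Retrosynthetic overview

- The cyclobutane and cyclopentane of the terpenoid cage are disconnected together (retro-[2+2], bonds C1′–C7′ and C2′–C6′) to give a 2H-pyran that carries a homoprenyl side chain.
- The pyran is opened (retro-oxa-6π) to a dienone whose C11=C1′ bond comes from an intermolecular aldol condensation between a dibenzo[b,f]oxepin-10(11H)-one (C11 enolate) and citral.
- The prenyl group comes from an aryl bromide handle (Stille allylation, then cross-metathesis); the oxepinone ring comes from Friedel–Crafts acylation of a 2-aryloxyphenylacetic acid.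
- That acid comes from a 2-aryloxybenzaldehyde (one-carbon homologation), itself made by SNAr of 3-methoxyphenol on a brominated o-fluorobenzaldehyde.
- Ring order: rings A and B are bought; then the oxepine ring; then the pyran ring; then cyclopentane and cyclobutane in one step; the enantiomers are separated last.

Assumption: the 2H-pyran intermediate cannot hold its C3′ configuration (reversible oxa-6π ring opening), so the cage is built as a racemate and resolved in the last step; the wanted enantiomer is assigned by ECD and optical rotation against the natural product.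

Names: dibenzo[b,f]oxepine numbering for the aryl core (ring A = C1–C4, O5, ring B = C6–C9, bridge C10/C11). Terpenoid carbons keep citral numbers C1′–C8′ (C1′ on C11, C3′ the O-bearing quaternary carbon). TBS = tert-butyldimethylsilyl, prenyl = 3-methylbut-2-en-1-yl, allyl = prop-2-en-1-yl.

## Route

Step 1
Reactants: 1 2-fluoro-4-methoxybenzaldehyde
Product: 2 5-bromo-2-fluoro-4-methoxybenzaldehyde
Conditions: Br2 (1.1 equiv), AcOH, 25 °C
Reagents that add atoms: bromine, BrBr
Why: Electrophilic aromatic bromination goes to C5, which is ortho to OMe, para to F, meta to CHO and less crowded than C3.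

Step 2
Reactants: 2 5-bromo-2-fluoro-4-methoxybenzaldehyde; 3 3-methoxyphenol
Product: 4 5-bromo-4-methoxy-2-(3-methoxyphenoxy)benzaldehyde
Conditions: K2CO3 (1.5 equiv), DMF, 110 °C
Reagents that add atoms: none
Why: SNAr of the phenoxide on the fluoride ortho to the formyl group (Meisenheimer stabilisation), while the bromide meta to CHO is not activated.

Step 3
Reactants: 4 5-bromo-4-methoxy-2-(3-methoxyphenoxy)benzaldehyde
Product: 5 1-bromo-5-ethenyl-2-methoxy-4-(3-methoxyphenoxy)benzene
Conditions: Ph3PCH3Br (1.3 equiv), KOtBu (1.25 equiv), THF, 0 → 25 °C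
Reagents that add atoms: methyltriphenylphosphonium bromide, C[P+](c1ccccc1)(c1ccccc1)c1ccccc1.[Br-]
Why: Wittig methylenation of a non-enolisable aryl aldehyde is dependable and leaves the aryl bromide and diaryl ether alone.

Step 4
Reactants: 5 1-bromo-5-ethenyl-2-methoxy-4-(3-methoxyphenoxy)benzene
Product: 7 2-[5-bromo-4-methoxy-2-(3-methoxyphenoxy)phenyl]ethan-1-ol, via alkylborane 6 (not isolated)
Conditions: 9-BBN (1.5 equiv), THF, 0 → 25 °C; then NaOH aq., H2O2, 0 → 25 °C
Reagents that add atoms: hydrogen peroxide, OO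
Why: Hydroboration–oxidation with the bulky 9-BBN puts boron on the terminal carbon of the styrene (anti-Markovnikov) and the C–B bond is oxidised with retention to the primary alcohol.

Step 5
Reactants: 7 2-[5-bromo-4-methoxy-2-(3-methoxyphenoxy)phenyl]ethan-1-ol
Product: 9 [5-bromo-4-methoxy-2-(3-methoxyphenoxy)phenyl]acetic acid, via aldehyde 8 (not isolated)
Conditions: TEMPO (2,2,6,6-tetramethylpiperidin-1-oxyl, 7 mol %), NaClO2 (2 equiv), NaOCl (2 mol %), MeCN/NaH2PO4–Na2HPO4 buffer (pH 6.7), 35 °C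
Reagents that add atoms: sodium chlorite, [Na+].[O-]Cl=O
Why: Oxoammonium oxidation to the aldehyde followed by chlorite (Pinnick-type) oxidation gives the arylacetic acid, and the buffered medium with only catalytic hypochlorite avoids ring chlorination.

Step 6
Reactants: 9 [5-bromo-4-methoxy-2-(3-methoxyphenoxy)phenyl]acetic acid
Product: 10 2-bromo-3,7-dimethoxydibenzo[b,f]oxepin-10(11H)-one
Conditions: P2O5 in MeSO3H (Eaton's reagent), 25 → 45 °C
Reagents that add atoms: none
Why: Intramolecular Friedel–Crafts acylation closes the seven-membered ring onto ring B at the only reachable position that is ortho to the ether oxygen and para to OMe.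

Step 7
Reactants: 10 2-bromo-3,7-dimethoxydibenzo[b,f]oxepin-10(11H)-one
Product: 12 2-bromo-3,7-dihydroxydibenzo[b,f]oxepin-10(11H)-one, via bis(dibromoboryl) ether 11 (not isolated)
Conditions: BBr3 (4 equiv), CH2Cl2, −78 → 0 °C; then H2O
Reagents that add atoms: none
Why: Lewis-acid ether cleavage (bromide attacks the O-methyl of the boron-complexed ether) removes both methyl groups before any alkene is present; the diaryl ether, ketone and aryl bromide are inert.

Step 8
Reactants: 12 2-bromo-3,7-dihydroxydibenzo[b,f]oxepin-10(11H)-one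
Product: 13 2-bromo-3,7-bis(TBSO)dibenzo[b,f]oxepin-10(11H)-one
Conditions: TBSCl (2.5 equiv), imidazole (5 equiv), DMF, 25 °C
Reagents that add atoms: tert-butyldimethylsilyl chloride, CC(C)(C)[Si](C)(C)Cl
Why: Imidazole-promoted O-silylation of both phenols gives ethers that survive amide bases and light and come off later with fluoride instead of acid.

Step 9
Reactants: 13 2-bromo-3,7-bis(TBSO)dibenzo[b,f]oxepin-10(11H)-one
Product: 14 2-allyl-3,7-bis(TBSO)dibenzo[b,f]oxepin-10(11H)-one
Conditions: allylSnBu3 (1.5 equiv), Pd(PPh3)4 (5 mol %), toluene, 105 °C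
Reagents that add atoms: allyltributylstannane, C=CC[Sn](CCCC)(CCCC)CCCC
Why: Stille coupling (oxidative addition of the aryl bromide to zerovalent palladium, transmetalation, reductive elimination) works under neutral conditions that spare the enolisable ketone and the silyl ethers.

Step 10
Reactants: 14 2-allyl-3,7-bis(TBSO)dibenzo[b,f]oxepin-10(11H)-one
Product: 15 2-prenyl-3,7-bis(TBSO)dibenzo[b,f]oxepin-10(11H)-one
Conditions: 2-methylbut-2-ene (large excess), second-generation Grubbs catalyst RuCl2(=CHPh)(PCy3)(H2IMes) (5 mol %), CH2Cl2, 40 °C (sealed)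
Reagents that add atoms: 2-methylbut-2-ene, CC=C(C)C
Why: Olefin cross-metathesis of a terminal allyl arene with excess 2-methylbut-2-ene gives the prenyl group cleanly and cannot give the branched (reverse-prenyl) isomer.

Step 11
Reactants: 15 2-prenyl-3,7-bis(TBSO)dibenzo[b,f]oxepin-10(11H)-one; 16 citral (3,7-dimethylocta-2,6-dienal, commercial E/Z mixture)
Product: 18 11-(1-hydroxy-3,7-dimethylocta-2,6-dien-1-yl)-2-prenyl-3,7-bis(TBSO)dibenzo[b,f]oxepin-10(11H)-one (mixture of diastereomers), via lithium enolate 17 (not isolated)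
Conditions: LiN(iPr)2 (1.1 equiv), THF, −78 °C; then 16 (1.3 equiv), −78 °C; AcOH quench at −78 °C
Reagents that add atoms: none
Why: Directed aldol addition: the ketone has a single, benzylic α-position (C11), so one enolate forms and adds 1,2 to the β,β-disubstituted enal to make the C11–C1′ bond; the new carbinol and C11 centres are lost in the next step, so their configuration does not matter.

Step 12
Reactants: 18 aldol adduct
Product: 21 (±)-2-prenyl-3,7-bis(TBSO)dibenzo[b,f]oxepine with a 2H-pyran fused across C10=C11 (ring O on C10; C1′H=C2′H on C11; C3′ bearing CH3 and 4-methylpent-3-en-1-yl), via acetate 19 (not isolated), via dienone 20 (not isolated)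
Conditions: Ac2O, Et3N, 4-(dimethylamino)pyridine (cat.), CH2Cl2, 0 → 25 °C; then DBU, 25 °C
Reagents that add atoms: none
Why: Acetylation and E1cB elimination give the cross-conjugated dienone, whose (11Z) isomer closes by oxa-6π electrocyclisation to the sterically favoured 2,2-disubstituted 2H-pyran (C3′ formed racemic); any (11E) isomer left over is isomerised and funnelled through the same closure by the light of step 13.

Step 13
Reactants: 21 (±)-2H-pyran
Product: 22 (±)-(1′R*,2′R*,3′R*,6′S*)-3,7-bis-O-TBS ether of the target (cyclobutane C1′–C2′–C6′–C7′ with gem-dimethyl C7′, cis-fused to cyclopentane and dihydropyran)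
Conditions: hν (365 nm), degassed benzene (5 mM), 20 °C
Reagents that add atoms: none
Why: Intramolecular [2+2] photocycloaddition of a 1,6-diene follows the rule of five (C2′–C6′ first, then C1′–C7′); the three-atom tether from C3′ lets the alkene reach only the pyran face that carries the side chain, so C1′, C2′ and C6′ are set all-cis relative to C3′ as one racemic diastereomer.

Step 14
Reactants: 22 (±)-bis-TBS cyclol
Product: 23 (±)-target (racemate of 24)
Conditions: Bu4NF (2.4 equiv), AcOH (2.4 equiv), THF, 0 °C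
Reagents that add atoms: none
Why: Fluoride-driven Si–O cleavage frees both phenols under buffered, non-acidic conditions, so the o-prenylphenol does not cyclise to a chroman and the enol ether is not hydrolysed.

Step 15
Reactants: 23 (±)-target
Product: 24 target, (1′R,2′R,3′R,6′S) enantiomer
Conditions: preparative chiral SFC, amylose tris(3,5-dimethylphenylcarbamate) phase, CO2/MeOH
Reagents that add atoms: none
Why: Resolution on a chiral stationary phase: the enantiomers of this rigid diphenol are separated on a polysaccharide phase and the wanted one is assigned by ECD and optical rotation against the natural product; no stereocentre is touched.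

## Compound list

1 | 2-fluoro-4-methoxybenzaldehyde | COc1ccc(C=O)c(F)c1 | starting material
2 | 5-bromo-2-fluoro-4-methoxybenzaldehyde | COc1cc(F)c(C=O)cc1Br | intermediate
3 | 3-methoxyphenol | COc1cccc(O)c1 | starting material
4 | 5-bromo-4-methoxy-2-(3-methoxyphenoxy)benzaldehyde | COc1cccc(Oc2cc(OC)c(Br)cc2C=O)c1 | intermediate
5 | 1-bromo-5-ethenyl-2-methoxy-4-(3-methoxyphenoxy)benzene | COc1cccc(Oc2cc(OC)c(Br)cc2C=C)c1 | intermediate
6 | 9-{2-[5-bromo-4-methoxy-2-(3-methoxyphenoxy)phenyl]ethyl}-9-borabicyclo[3.3.1]nonane | COc1cccc(Oc2cc(OC)c(Br)cc2CCB2C3CCCC2CCC3)c1 | intermediate (not isolated)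
7 | 2-[5-bromo-4-methoxy-2-(3-methoxyphenoxy)phenyl]ethan-1-ol | COc1cccc(Oc2cc(OC)c(Br)cc2CCO)c1 | intermediate
8 | [5-bromo-4-methoxy-2-(3-methoxyphenoxy)phenyl]acetaldehyde | COc1cccc(Oc2cc(OC)c(Br)cc2CC=O)c1 | intermediate (not isolated)
9 | [5-bromo-4-methoxy-2-(3-methoxyphenoxy)phenyl]acetic acid | COc1cccc(Oc2cc(OC)c(Br)cc2CC(=O)O)c1 | intermediate
10 | 2-bromo-3,7-dimethoxydibenzo[b,f]oxepin-10(11H)-one | COc1ccc2c(c1)Oc1cc(OC)c(Br)cc1CC2=O | intermediate
11 | 2-bromo-3,7-bis[(dibromoboranyl)oxy]dibenzo[b,f]oxepin-10(11H)-one | BrB(Br)Oc1ccc2c(c1)Oc1cc(OB(Br)Br)c(Br)cc1CC2=O | intermediate (not isolated)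
12 | 2-bromo-3,7-dihydroxydibenzo[b,f]oxepin-10(11H)-one | Oc1ccc2c(c1)Oc1cc(O)c(Br)cc1CC2=O | intermediate
13 | 2-bromo-3,7-bis(TBSO)dibenzo[b,f]oxepin-10(11H)-one | CC(C)(C)[Si](C)(C)Oc1ccc2c(c1)Oc1cc(O[Si](C)(C)C(C)(C)C)c(Br)cc1CC2=O | intermediate
14 | 2-allyl-3,7-bis(TBSO)dibenzo[b,f]oxepin-10(11H)-one | CC(C)(C)[Si](C)(C)Oc1ccc2c(c1)Oc1cc(O[Si](C)(C)C(C)(C)C)c(CC=C)cc1CC2=O | intermediate
15 | 2-prenyl-3,7-bis(TBSO)dibenzo[b,f]oxepin-10(11H)-one | CC(C)(C)[Si](C)(C)Oc1ccc2c(c1)Oc1cc(O[Si](C)(C)C(C)(C)C)c(CC=C(C)C)cc1CC2=O | intermediate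
16 | citral (3,7-dimethylocta-2,6-dienal, E/Z mixture at C2=C3, hence no geometry in the SMILES) | CC(C)=CCCC(C)=CC=O | starting material
17 | lithium 2-prenyl-3,7-bis(TBSO)dibenzo[b,f]oxepin-10-olate | [Li+].[O-]C1=Cc2cc(CC=C(C)C)c(O[Si](C)(C)C(C)(C)C)cc2Oc2cc(O[Si](C)(C)C(C)(C)C)ccc12 | intermediate (not isolated)
18 | 11-(1-hydroxy-3,7-dimethylocta-2,6-dien-1-yl)-2-prenyl-3,7-bis(TBSO)dibenzo[b,f]oxepin-10(11H)-one (mixture of diastereomers and alkene isomers, so no stereodescriptors) | CC(C)=CCc1cc2c(cc1O[Si](C)(C)C(C)(C)C)Oc1cc(O[Si](C)(C)C(C)(C)C)ccc1C(=O)C2C(O)C=C(C)CCC=C(C)C | intermediate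
19 | 11-(1-acetoxy-3,7-dimethylocta-2,6-dien-1-yl)-2-prenyl-3,7-bis(TBSO)dibenzo[b,f]oxepin-10(11H)-one | CC(C)=CCc1cc2c(cc1O[Si](C)(C)C(C)(C)C)Oc1cc(O[Si](C)(C)C(C)(C)C)ccc1C(=O)C2C(OC(C)=O)C=C(C)CCC=C(C)C | intermediate (not isolated)
20 | (11Z)-11-(3,7-dimethylocta-2,6-dien-1-ylidene)-2-prenyl-3,7-bis(TBSO)dibenzo[b,f]oxepin-10(11H)-one | CC(C)=CCc1cc2c(cc1O[Si](C)(C)C(C)(C)C)Oc1cc(O[Si](C)(C)C(C)(C)C)ccc1C(=O)/C2=C\C=C(C)CCC=C(C)C | intermediate (not isolated)
21 | (±)-2H-pyran fused across C10=C11 of 2-prenyl-3,7-bis(TBSO)dibenzo[b,f]oxepine (C3′ racemic, left unspecified) | CC(C)=CCc1cc2c(cc1O[Si](C)(C)C(C)(C)C)Oc1cc(O[Si](C)(C)C(C)(C)C)ccc1C1=C2C=CC(C)(CCC=C(C)C)O1 | intermediate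
22 | (±)-(1′R*,2′R*,3′R*,6′S*)-3,7-bis-O-TBS ether of the target (racemate; SMILES shows the enantiomer that leads to 24) | CC(C)=CCc1cc2c(cc1O[Si](C)(C)C(C)(C)C)Oc1cc(O[Si](C)(C)C(C)(C)C)ccc1C1=C2[C@@H]2[C@H]3[C@H](CC[C@@]3(C)O1)C2(C)C | intermediate
23 | (±)-target (racemate; SMILES shows the enantiomer that is 24, its mirror image is present in equal amount) | CC(C)=CCc1cc2c(cc1O)Oc1cc(O)ccc1C1=C2[C@@H]2[C@H]3[C@H](CC[C@@]3(C)O1)C2(C)C | intermediate
24 | (1′R,2′R,3′R,6′S)-3,7-dihydroxy-2-prenyl-dibenzo[b,f]oxepine fused at C10–C11 to the all-cis cyclol cage (CNP0185814.1) | CC(C)=CCc1cc2c(cc1O)Oc1cc(O)ccc1C1=C2[C@@H]2[C@H]3[C@H](CC[C@@]3(C)O1)C2(C)C | target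

## Step count and risks

Total steps: 15. Longest linear sequence: 15 steps (1 → 24); 3 and 16 enter as bought materials.

**Step 9 (Stille coupling).** The bromide is electron-rich and flanked by a bulky silyl ether, so oxidative addition may be slow. The fallback moves the coupling ahead of the protecting-group exchange. It sets out from 10: allyltributylstannane and Pd(PPh3)4 in toluene at 105 °C give 2-allyl-3,7-dimethoxydibenzo[b,f]oxepin-10(11H)-one F1, where only a methoxy group flanks the bromide. BBr3 at −78 → 0 °C, which a monosubstituted allyl group tolerates, then gives, by way of 2-allyl-3,7-bis[(dibromoboranyl)oxy]dibenzo[b,f]oxepin-10(11H)-one F2, the diphenol 2-allyl-3,7-dihydroxydibenzo[b,f]oxepin-10(11H)-one F3. TBSCl and imidazole silylate it, and the route is rejoined at 14.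

**Step 12 (elimination and oxa-6π closure).** The aldol may revert, or the elimination may stall at the (11E)-dienone that cannot close. The fallback replaces the stepwise anionic aldol/elimination by an amine-mediated Knoevenagel cascade. It sets out from 15: 15 and citral 16 are heated with ethylenediammonium diacetate (20 mol %) in toluene at 80 °C. Reversible amine addition keeps the dienone isomers in equilibrium so that they drain through 20 into the pyran, and the route is rejoined at 21 (steps 11 and 12 are both bypassed). Compounds beyond the list: none F0.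

**Step 13 (photocycloaddition).** Competing photochemistry of the extended chromophore could lower the yield. The fallback uses an acid-promoted (cationic) [2+2], and therefore moves prenyl installation to the end so that no acid-sensitive prenyl group is present. It sets out from 14:
- LiN(iPr)2 gives the lithium enolate of 14 F4, which adds to citral 16 to give the allyl aldol adduct F5.
- Acetylation gives the allyl acetate F6; DBU elimination by way of the allyl (11Z)-dienone F7 gives the allyl 2H-pyran F8.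
- CF3CO2H in CH2Cl2 at 0 °C then closes the cage to the allyl cyclol F9 (racemic, same relative configuration as 22).
- Cross-metathesis of F9 with 2-methylbut-2-ene (second-generation Grubbs catalyst RuCl2(=CHPh)(PCy3)(H2IMes)) returns to 22; the tetrasubstituted enol ether is inert to the catalyst.

## Further compounds

F1 | step 9 | 2-allyl-3,7-dimethoxydibenzo[b,f]oxepin-10(11H)-one | COc1ccc2c(c1)Oc1cc(OC)c(CC=C)cc1CC2=O
F2 | step 9 | 2-allyl-3,7-bis[(dibromoboranyl)oxy]dibenzo[b,f]oxepin-10(11H)-one | BrB(Br)Oc1ccc2c(c1)Oc1cc(OB(Br)Br)c(CC=C)cc1CC2=O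
F3 | step 9 | 2-allyl-3,7-dihydroxydibenzo[b,f]oxepin-10(11H)-one | Oc1ccc2c(c1)Oc1cc(O)c(CC=C)cc1CC2=O
F0 | step 12 | none | none
F4 | step 13 | lithium 2-allyl-3,7-bis(TBSO)dibenzo[b,f]oxepin-10-olate | [Li+].[O-]C1=Cc2cc(CC=C)c(O[Si](C)(C)C(C)(C)C)cc2Oc2cc(O[Si](C)(C)C(C)(C)C)ccc12
F5 | step 13 | 2-allyl-11-(1-hydroxy-3,7-dimethylocta-2,6-dien-1-yl)-3,7-bis(TBSO)dibenzo[b,f]oxepin-10(11H)-one (mixture of diastereomers) | C=CCc1cc2c(cc1O[Si](C)(C)C(C)(C)C)Oc1cc(O[Si](C)(C)C(C)(C)C)ccc1C(=O)C2C(O)C=C(C)CCC=C(C)C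
F6 | step 13 | 11-(1-acetoxy-3,7-dimethylocta-2,6-dien-1-yl)-2-allyl-3,7-bis(TBSO)dibenzo[b,f]oxepin-10(11H)-one | C=CCc1cc2c(cc1O[Si](C)(C)C(C)(C)C)Oc1cc(O[Si](C)(C)C(C)(C)C)ccc1C(=O)C2C(OC(C)=O)C=C(C)CCC=C(C)C
F7 | step 13 | (11Z)-2-allyl-11-(3,7-dimethylocta-2,6-dien-1-ylidene)-3,7-bis(TBSO)dibenzo[b,f]oxepin-10(11H)-one | C=CCc1cc2c(cc1O[Si](C)(C)C(C)(C)C)Oc1cc(O[Si](C)(C)C(C)(C)C)ccc1C(=O)/C2=C\C=C(C)CCC=C(C)C
F8 | step 13 | (±)-2H-pyran fused across C10=C11 of 2-allyl-3,7-bis(TBSO)dibenzo[b,f]oxepine (allyl analogue of 21) | C=CCc1cc2c(cc1O[Si](C)(C)C(C)(C)C)Oc1cc(O[Si](C)(C)C(C)(C)C)ccc1C1=C2C=CC(C)(CCC=C(C)C)O1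
F9 | step 13 | (±)-(1′R*,2′R*,3′R*,6′S*)-2-allyl analogue of 22 (racemate; one enantiomer drawn) | C=CCc1cc2c(cc1O[Si](C)(C)C(C)(C)C)Oc1cc(O[Si](C)(C)C(C)(C)C)ccc1C1=C2[C@@H]2[C@H]3[C@H](CC[C@@]3(C)O1)C2(C)C
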